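**Retrosynthetic overview**
1. Numbering: the side chain runs from C1′ (benzylic CH2) to C16′, and C20′ is the CH2OAc carbon on C3′. The bicycle is a 2,8-dioxabicyclo[3.2.1]octane built from an oxolane ring (O, C4′, C5′, C6′, C7′) and a 1,3-dioxane ring (C4′, O, C9′, C8′, C7′, O) that share ketal carbon C4′.
2. Enabling feature: in the C2′(OAc)–C3′(OH) glycol, C3′ is a fully substituted carbinol flanked by C20′H2O and the bulky bridgehead ketal carbon C4′. This glycol is the opened form of a terminal oxirane C2′H2–O–C3′, and C1′, being benzylic on an electron-rich ring, migrates readily from boron.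
3. Key disconnection C1′–C2′: lithiated oxirane plus benzylic pinacol boronate, 1,2-metallate shift, then oxidation. One flask unites arene and terpenoid halves, sets C2′, unmasks the C3′ carbinol and installs the C2′ oxygen.
4. The oxirane comes from Sharpless epoxidation (sets C3′) of a 2-substituted allylic alcohol, itself made from a γ-lactone and a 2-lithioallyl ether. Ring order: the oxolane ring is carried first as the lactone from (R)-linalool (C7′), and the 1,3-dioxane ring closes second under acid (C4′ fixed by the bicycle). C9′ is set by catalytic asymmetric alkenylzinc addition and the E-alkene by carboalumination.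
5. Endgame: desilylation, acetylation of the primary and secondary OH only, oxidative demethylation to the quinone, and dithionite reduction. The arene ring is bought, not built.

Key step: step 14

Remark: the sense of induction in steps 7 and 10 is assigned from the usual empirical models (amino-alcohol-catalysed organozinc addition; L-(+)-tartrate turns allyl alcohol into (S)-glycidol), and commercial (R)-(−)-linalool is taken as enantiopure.

Step 1
Reactants: 1 (R)-(−)-linalool
Product: 3 (5R)-5-ethenyl-5-methyloxolan-2-ol (lactol; both anomers), via ozonide 2 (not isolated)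
Conditions: O3 (1 equiv), CH2Cl2, −78 °C; Me2S, −78 °C → rt
Reagents that add atoms: ozone [O-][O+]=O
Why: Chemoselective ozonolysis, in which the electron-rich trisubstituted alkene consumes one equivalent of ozone far faster than the vinyl group and the freed γ-hydroxy aldehyde closes to the lactol, while C7′ comes unchanged from the chiral pool.

Step 2
Reactants: 3 (5R)-5-ethenyl-5-methyloxolan-2-ol
Product: 4 (5R)-5-ethenyl-5-methyloxolan-2-one
Conditions: TEMPO (10 mol %), PhI(OAc)2, CH2Cl2, rt
Reagents that add atoms: none
Why: Oxoammonium (TEMPO) oxidation of a lactol to the γ-lactone, which masks both the C7′ tertiary alcohol and the C4′ carbonyl and leaves the vinyl group alone.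

Step 3
Reactants: 4 (5R)-5-ethenyl-5-methyloxolan-2-one
Product: 6 (5R)-5-(2-hydroxyethyl)-5-methyloxolan-2-one, via B-alkyl-9-BBN adduct 5 (not isolated)
Conditions: 9-BBN, THF, 0 °C → rt; NaBO3·4H2O, H2O, rt
Reagents that add atoms: sodium perborate [Na+].[Na+].O[B-]1(O)OO[B-](O)(O)OO1
Why: Anti-Markovnikov hydroboration–oxidation, in which 9-BBN places boron on the terminal vinyl carbon without reducing the lactone and perborate oxidises the C–B bond without opening the lactone.

Step 4
Reactants: 6 (5R)-5-(2-hydroxyethyl)-5-methyloxolan-2-one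
Product: 7 [(2R)-2-methyl-5-oxooxolan-2-yl]acetaldehyde
Conditions: Dess–Martin periodinane, CH2Cl2, 0 °C → rt; used at once
Reagents that add atoms: none
Why: Dess–Martin oxidation gives the aldehyde under non-basic conditions, so the β-acyloxy aldehyde should not eliminate.

Step 5
Reactants: 8 5-bromo-2-methylpent-2-ene
Product: 9 6-methylhept-5-en-1-yne
Conditions: LiC≡CH·H2NCH2CH2NH2, DMSO, 10 °C → rt
Reagents that add atoms: lithium acetylide–ethylenediamine complex [Li]C#C.NCCN
Why: SN2 alkylation of lithium acetylide by an unhindered primary bromide.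

Step 6
Reactants: 9 6-methylhept-5-en-1-yne
Product: 11 (E)-1-iodo-2,6-dimethylhepta-1,5-diene, via alkenylalane 10 (not isolated)
Conditions: Me3Al, Cp2ZrCl2 (25 mol %), CH2Cl2, 0 °C → rt; I2, THF, −30 °C
Reagents that add atoms: trimethylaluminium C[Al](C)C; iodine II
Why: Negishi zirconium-catalysed carboalumination adds CH3 and Al syn across the terminal alkyne (Al terminal), and iodinolysis with retention fixes the E geometry of the C10′=C11′ alkene.

Step 7
Reactants: 7 [(2R)-2-methyl-5-oxooxolan-2-yl]acetaldehyde; 11 (E)-1-iodo-2,6-dimethylhepta-1,5-diene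
Product: 14 (5R)-5-[(2S,3E)-2-hydroxy-4,8-dimethylnona-3,7-dienyl]-5-methyloxolan-2-one, via alkenyllithium 12 (not isolated), via dialkenylzinc 13 (not isolated)
Conditions: 11, t-BuLi (2 equiv per iodide), Et2O, −78 °C; ZnBr2 (0.5 equiv per alkenyllithium), → 0 °C; Et2NCH2CH2NEt2, (2R)-(+)-3-exo-morpholinoisoborneol (10 mol %), 7, toluene, 0 °C
Reagents that add atoms: none
Why: Catalytic asymmetric alkenylzinc addition to an aldehyde, in which the amino-alcohol zinc complex should deliver the alkenyl group to the Re face to give (9′S) under catalyst control, the diamine masks the lithium salts and the lactone is inert to organozinc.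

Step 8
Reactants: 15 2-bromoprop-2-en-1-ol
Product: 16 2-[(2-bromoprop-2-enyl)oxy]oxane (THP ether)
Conditions: 3,4-dihydro-2H-pyran, PPTS (cat.), CH2Cl2, rt
Reagents that add atoms: 3,4-dihydro-2H-pyran C1=COCCC1
Why: Acid-catalysed THP acetal formation gives a silicon-free protecting group that cannot migrate to the later vinyl anion and falls off in the acid stage of step 9.

Step 9
Reactants: 14 (5R)-5-[(2S,3E)-2-hydroxy-4,8-dimethylnona-3,7-dienyl]-5-methyloxolan-2-one; 16 2-[(2-bromoprop-2-enyl)oxy]oxane
Product: 19 2-{(1R,3S,5R)-3-[(1E)-2,6-dimethylhepta-1,5-dienyl]-5-methyl-2,8-dioxabicyclo[3.2.1]octan-1-yl}prop-2-en-1-ol, via 2-lithioallyl THP ether 17 (not isolated), via hemiketal 18 (not isolated)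
Conditions: 16 (2.2 equiv), t-BuLi, Et2O, −78 °C; 14, THF, −78 °C; H2O; then camphorsulfonic acid (10 mol %), MeOH, 0 °C → rt
Reagents that add atoms: none
Why: Mono-addition of an alkenyllithium to a γ-lactone (the lithium hemiketal persists at −78 °C and one equivalent of 17 serves as base for the C9′ OH) followed by acid-catalysed acetal exchange, in which the THP group is lost and the C9′ OH attacks the C4′ oxocarbenium ion to close the 1,3-dioxane ring, C4′ taking the only configuration the C7′-anchored bicycle allows with the alkenyl group equatorial.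

Step 10
Reactants: 19 allylic alcohol of step 9
Product: 20 {(2S)-2-[(1R,3S,5R)-3-[(1E)-2,6-dimethylhepta-1,5-dienyl]-5-methyl-2,8-dioxabicyclo[3.2.1]octan-1-yl]oxiran-2-yl}methanol
Conditions: Ti(OiPr)4 (10 mol %), L-(+)-diisopropyl tartrate (12 mol %), t-BuOOH, 4 Å molecular sieves, CH2Cl2, −20 °C
Reagents that add atoms: tert-butyl hydroperoxide CC(C)(C)OO
Why: Sharpless asymmetric epoxidation touches only the alkene of the titanium-bound allylic alcohol (both trisubstituted alkenes are spectators), and L-(+)-tartrate should deliver oxygen in the sense allyl alcohol → (S)-glycidol, setting (3′S) under reagent control.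

Step 11
Reactants: 20 epoxy alcohol
Product: 21 triethylsilyl ether of 20
Conditions: Et3SiCl, imidazole, CH2Cl2, 0 °C
Reagents that add atoms: chlorotriethylsilane CC[Si](Cl)(CC)CC
Why: Standard silylation removes the acidic proton before the amide base is used and keeps the C20′ arm small.

Step 12
Reactants: 22 2,5-dimethoxytoluene
Product: 23 1-(chloromethyl)-2,5-dimethoxy-4-methylbenzene
Conditions: (CH2O)n, HCl (g), conc. aq. HCl, 1,4-dioxane, 0 °C → rt
Reagents that add atoms: formaldehyde C=O; hydrogen chloride Cl
Why: Blanc chloromethylation attacks the position ortho to a methoxy group and para to the methyl group, the site at which this arene is also formylated.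

Step 13
Reactants: 23 1-(chloromethyl)-2,5-dimethoxy-4-methylbenzene
Product: 24 2-(2,5-dimethoxy-4-methylbenzyl)-4,4,5,5-tetramethyl-1,3,2-dioxaborolane
Conditions: B2pin2, Pd(dba)2 (3 mol %), P(4-MeOC6H4)3 (6 mol %), KOAc, toluene, 50 °C
Reagents that add atoms: bis(pinacolato)diboron CC1(C)OB(OC1(C)C)B1OC(C)(C)C(C)(C)O1
Why: Miyaura borylation of a benzylic chloride (oxidative addition to zerovalent palladium, acetate-assisted transmetalation, reductive elimination).

Step 14
Reactants: 21 triethylsilyl ether of the epoxy alcohol; 24 benzylic pinacol boronate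
Product: 28 (2′R,3′S)-C2′ carbinol bearing TES ethers on the C3′ and C20′ oxygens, via lithiated oxirane 25 (not isolated), via boronate complex 26 (not isolated), via silyloxy boronic ester 27 (not isolated)
Conditions: 21, 24 (1.5 equiv), THF, −30 °C, slow addition of lithium 2,2,6,6-tetramethylpiperidide (from the amine and n-BuLi); Et3SiOTf, −78 °C → rt; then 30 % H2O2, 2 M NaOH, THF, 0 °C
Reagents that add atoms: triethylsilyl trifluoromethanesulfonate CC[Si](CC)(CC)OS(=O)(=O)C(F)(F)F; hydrogen peroxide OO
Why: Proposed new method: the hindered lithium amide should remove, in the presence of 24, the oxirane C2′–H that lies trans to bridgehead ketal carbon C4′ (cis to the CH2OSi arm), the carbenoid 25 is captured at once with retention by boron to give ate complex 26, silylation of the oxirane oxygen then triggers an antiperiplanar 1,2-shift of benzylic C1′ from boron to C2′ with inversion, which forms the C1′–C2′ bond, opens the three-membered ring and releases the C3′ oxygen as its TES ether (27), and peroxide replaces boron by OH with retention. The closest known reaction type is the homologation of pinacol boronic esters with lithiated monosubstituted terminal epoxides (a Matteson-type 1,2-metallate rearrangement) followed by oxidation to 1,2-diols; the 2,2-disubstituted oxirane and the benzylic migrating group are new here. No ring is closed: the only ring event is the stereospecific opening of the oxirane, and both ketal rings are spectators. The one new stereocentre, C2′, follows from the sequence trans-selective lithiation, retentive borylation, invertive migration and retentive oxidation, so it is relayed from the Sharpless-set C3′, which keeps its C–O bond and configuration. The step needs (a) a choice between the two diastereotopic C2′–H bonds, secured by the size difference between a CH2OSi arm and a fully substituted bicyclic carbon, (b) capture of the carbenoid faster than its 1,2-hydride shift to an enolate, secured by in situ trapping, and (c) metalation of the oxirane rather than the benzylic CH2 of 24, favoured by lithium–oxirane precoordination and the two donor methoxy groups and supported by slow addition of the amide to excess 24.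

Step 15
Reactants: 28 bis-TES carbinol
Product: 29 (2′R,3′S)-C2′,C3′,C20′-triol (arene as dimethyl ether)
Conditions: Bu4NF, THF, 0 °C → rt
Reagents that add atoms: none
Why: Fluoride-induced cleavage of both triethylsilyl ethers, at a stage where no ester or other fluoride- or base-sensitive group is present.

Step 16
Reactants: 29 triol
Product: 30 C2′,C20′-diacetate with free C3′ OH (arene as dimethyl ether)
Conditions: Ac2O, pyridine, DMAP (cat.), CH2Cl2, 0 °C → rt
Reagents that add atoms: acetic anhydride CC(=O)OC(C)=O
Why: Standard acylation reaches the primary C20′ and secondary C2′ hydroxyls, whereas the tertiary C3′ hydroxyl next to the ketal carbon is too hindered and stays free, which is the acetate pattern of the target.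

Step 17
Reactants: 30 diacetate dimethyl ether
Product: 31 2-methyl-5-alkyl-1,4-benzoquinone diacetate
Conditions: (NH4)2Ce(NO3)6, MeCN–H2O, 0 °C, short contact; NaHCO3 quench
Reagents that add atoms: water O
Why: Oxidative demethylation of a 1,4-dimethoxyarene by tetravalent cerium, routinely run on polyprenylated arenes, is faster than attack on isolated trisubstituted alkenes, and short contact at 0 °C should spare the ketal and the acetates.

Step 18
Reactants: 31 quinone diacetate
Product: 32 target CNP0160303.2
Conditions: Na2S2O4, EtOAc–H2O, rt, argon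
Reagents that add atoms: none
Why: Dithionite reduction of a 1,4-benzoquinone to the hydroquinone under neutral two-phase conditions touches no other group and no stereocentre.

**Compound list**
1 | (R)-(−)-linalool, (3R)-3,7-dimethylocta-1,6-dien-3-ol | CC(C)=CCC[C@](C)(C=C)O | starting material
2 | secondary ozonide (1,2,4-trioxolane) of the trisubstituted alkene of 1 | CC1(C)OOC(CC[C@](C)(C=C)O)O1 | intermediate
3 | (5R)-5-ethenyl-5-methyloxolan-2-ol | OC1CC[C@](C)(C=C)O1 | intermediate
4 | (5R)-5-ethenyl-5-methyloxolan-2-one | O=C1CC[C@](C)(C=C)O1 | intermediate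
5 | 9-BBN adduct of 4, boron on the terminal carbon | O=C1CC[C@](C)(CCB2C3CCCC2CCC3)O1 | intermediate
6 | (5R)-5-(2-hydroxyethyl)-5-methyloxolan-2-one | O=C1CC[C@](C)(CCO)O1 | intermediate
7 | [(2R)-2-methyl-5-oxooxolan-2-yl]acetaldehyde | O=C1CC[C@](C)(CC=O)O1 | intermediate
8 | 5-bromo-2-methylpent-2-ene | CC(C)=CCCBr | starting material
9 | 6-methylhept-5-en-1-yne | C#CCCC=C(C)C | intermediate
10 | (E)-(2,6-dimethylhepta-1,5-dienyl)dimethylalane | C[Al](C)/C=C(\C)CCC=C(C)C | intermediate
11 | (E)-1-iodo-2,6-dimethylhepta-1,5-diene | I/C=C(\C)CCC=C(C)C | intermediate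
12 | (E)-(2,6-dimethylhepta-1,5-dienyl)lithium | [Li]/C=C(\C)CCC=C(C)C | intermediate
13 | bis[(E)-2,6-dimethylhepta-1,5-dienyl]zinc | CC(C)=CCC/C(C)=C/[Zn]/C=C(\C)CCC=C(C)C | intermediate
14 | (5R)-5-[(2S,3E)-2-hydroxy-4,8-dimethylnona-3,7-dienyl]-5-methyloxolan-2-one | O=C1CC[C@](C)(C[C@@H](/C=C(\C)CCC=C(C)C)O)O1 | intermediate
15 | 2-bromoprop-2-en-1-ol | C=C(Br)CO | starting material
16 | 2-[(2-bromoprop-2-enyl)oxy]oxane | C=C(Br)COC1CCCCO1 | intermediate
17 | 2-lithioallyl THP ether | [Li]C(=C)COC1CCCCO1 | intermediate
18 | hemiketal from addition of 17 to 14 (C4′ OH, C9′ OH free) | C=C(COC2CCCCO2)C1(O)CC[C@](C)(C[C@@H](/C=C(\C)CCC=C(C)C)O)O1 | intermediate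
19 | 2-{(1R,3S,5R)-3-[(1E)-2,6-dimethylhepta-1,5-dienyl]-5-methyl-2,8-dioxabicyclo[3.2.1]octan-1-yl}prop-2-en-1-ol | C=C(CO)[C@]12CC[C@](C)(C[C@@H](/C=C(\C)CCC=C(C)C)O1)O2 | intermediate
20 | (3′S)-epoxy alcohol, oxirane C2′H2–O–C3′, C20′H2OH | OC[C@]3(CO3)[C@]12CC[C@](C)(C[C@@H](/C=C(\C)CCC=C(C)C)O1)O2 | intermediate
21 | triethylsilyl ether of 20 | CC[Si](CC)(CC)OC[C@]3(CO3)[C@]12CC[C@](C)(C[C@@H](/C=C(\C)CCC=C(C)C)O1)O2 | intermediate
22 | 2,5-dimethoxytoluene | COc1ccc(OC)c(C)c1 | starting material
23 | 1-(chloromethyl)-2,5-dimethoxy-4-methylbenzene | COc1cc(CCl)c(OC)cc1C | intermediate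
24 | 2-(2,5-dimethoxy-4-methylbenzyl)-4,4,5,5-tetramethyl-1,3,2-dioxaborolane | COc1cc(CB2OC(C)(C)C(C)(C)O2)c(OC)cc1C | intermediate
25 | C2′-lithiated oxirane, Li cis to the CH2OSi arm | CC[Si](CC)(CC)OC[C@]3([C@@H]([Li])O3)[C@]12CC[C@](C)(C[C@@H](/C=C(\C)CCC=C(C)C)O1)O2 | intermediate
26 | lithium oxiranyl(benzyl)pinacolatoborate | [Li+].CC[Si](CC)(CC)OC[C@]3([C@@H]([B-]4(Cc5cc(OC)c(C)cc5OC)OC(C)(C)C(C)(C)O4)O3)[C@]12CC[C@](C)(C[C@@H](/C=C(\C)CCC=C(C)C)O1)O2 | intermediate
27 | C2′ pinacol boronate with C3′ and C20′ OTES | CC[Si](CC)(CC)OC[C@](O[Si](CC)(CC)CC)([C@@H](Cc1cc(OC)c(C)cc1OC)B3OC(C)(C)C(C)(C)O3)[C@]12CC[C@](C)(C[C@@H](/C=C(\C)CCC=C(C)C)O1)O2 | intermediate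
28 | (2′R,3′S)-C2′ carbinol with C3′ and C20′ OTES | CC[Si](CC)(CC)OC[C@](O[Si](CC)(CC)CC)([C@@H](Cc1cc(OC)c(C)cc1OC)O)[C@]12CC[C@](C)(C[C@@H](/C=C(\C)CCC=C(C)C)O1)O2 | intermediate
29 | (2′R,3′S)-triol, arene as dimethyl ether | OC[C@](O)([C@@H](Cc1cc(OC)c(C)cc1OC)O)[C@]12CC[C@](C)(C[C@@H](/C=C(\C)CCC=C(C)C)O1)O2 | intermediate
30 | C2′,C20′-diacetate, arene as dimethyl ether | CC(=O)OC[C@](O)([C@@H](Cc1cc(OC)c(C)cc1OC)OC(C)=O)[C@]12CC[C@](C)(C[C@@H](/C=C(\C)CCC=C(C)C)O1)O2 | intermediate
31 | quinone diacetate | CC(=O)OC[C@](O)([C@@H](CC1=CC(=O)C(C)=CC1=O)OC(C)=O)[C@]12CC[C@](C)(C[C@@H](/C=C(\C)CCC=C(C)C)O1)O2 | intermediate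
32 | CNP0160303.2 | CC(=O)OC[C@](O)([C@@H](Cc1cc(O)c(C)cc1O)OC(C)=O)[C@]12CC[C@](C)(C[C@@H](/C=C(\C)CCC=C(C)C)O1)O2 | target

**Step count and risks**

Total step count: 18. Longest linear sequence: 13 steps (1–4, 7, 9–11, 14–18).

1. **Step 14 (bears the label).** What may go wrong:
   - The amide may metalate the benzylic CH2 of the boronate instead of the oxirane.
   - The carbenoid may collapse by 1,2-hydride shift before it meets boron.
   - The choice between the two diastereotopic C2′–H bonds may be poor.

   The fallback uses known chemistry, sets out from 21 and returns at 29. The oxirane is opened at its unhindered CH2 terminus with CsOAc in DMF to the hydroxy acetate F1. Methanolysis (K2CO3, MeOH) gives the diol F2, and Parikh–Doering oxidation of its only primary OH gives the α-hydroxy aldehyde F3. The benzylic Grignard reagent F4, made from chloride 23 and magnesium, is added in excess in THF at −78 °C. The first equivalent forms the C3′ magnesium alkoxide. Cram-chelate control (a five-membered chelate of alkoxide and aldehyde oxygens, with attack from the side of the small CH2OSi arm and away from the bicycle) should then give the (2′R) mono-TES diol F5. Bu4NF converts F5 into triol 29.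

2. **Step 7.** What may go wrong:
   - The lactone carboxylate may β-eliminate from the aldehyde in the amine-containing medium.
   - Facial selectivity at C9′ may be insufficient.

   The fallback sets out from 7 and 11 and returns at 14. A neutral Nozaki–Hiyama–Kishi coupling (CrCl2 as the divalent chromium source, NiCl2 cat., DMSO–THF) gives the C9′-epimeric allylic alcohol F6. Dess–Martin oxidation gives the enone F7. Corey–Bakshi–Shibata reduction with the (R)-methyl oxazaborolidine and catecholborane then sets (9′S) by hydride delivery instead of C–C bond formation.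

3. **Step 9.** What may go wrong:
   - The alkenyllithium may add twice or enolise the lactone.
   - The allylic C9′ alcohol may ionise during the acid stage.

   The fallback sets out from 14 and returns at 19. The lactone is opened with MeNH(OMe)·HCl and i-PrMgCl to the Weinreb amide diol F8. Both hydroxyls are silylated (Et3SiOTf, 2,6-lutidine) to the bis-TES amide F9. One equivalent of 17 gives the enone F10 without over-addition. Mild acid (PPTS, MeOH) then removes both TES groups and the THP group and closes the ketal to 19.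

**Further compounds**
F1 | step 14 | C2′ acetate, C3′ OH, C20′ OTES | CC[Si](CC)(CC)OC[C@](O)(COC(C)=O)[C@]12CC[C@](C)(C[C@@H](/C=C(\C)CCC=C(C)C)O1)O2
F2 | step 14 | C2′,C3′-diol, C20′ OTES | CC[Si](CC)(CC)OC[C@](O)(CO)[C@]12CC[C@](C)(C[C@@H](/C=C(\C)CCC=C(C)C)O1)O2
F3 | step 14 | α-hydroxy aldehyde (C2′ CHO), C20′ OTES | CC[Si](CC)(CC)OC[C@](O)(C=O)[C@]12CC[C@](C)(C[C@@H](/C=C(\C)CCC=C(C)C)O1)O2
F4 | step 14 | (2,5-dimethoxy-4-methylbenzyl)magnesium chloride | COc1cc(C[Mg]Cl)c(OC)cc1C
F5 | step 14 | (2′R,3′S)-diol, C20′ OTES | CC[Si](CC)(CC)OC[C@](O)([C@@H](Cc1cc(OC)c(C)cc1OC)O)[C@]12CC[C@](C)(C[C@@H](/C=C(\C)CCC=C(C)C)O1)O2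
F6 | step 7 | C9′-epimeric hydroxy lactone | O=C1CC[C@](C)(CC(O)/C=C(\C)CCC=C(C)C)O1
F7 | step 7 | C9′ enone lactone | O=C1CC[C@](C)(CC(=O)/C=C(\C)CCC=C(C)C)O1
F8 | step 9 | Weinreb amide diol | CON(C)C(=O)CC[C@](C)(C[C@@H](/C=C(\C)CCC=C(C)C)O)O
F9 | step 9 | bis-TES Weinreb amide | CON(C)C(=O)CC[C@](C)(C[C@@H](/C=C(\C)CCC=C(C)C)O[Si](CC)(CC)CC)O[Si](CC)(CC)CC
F10 | step 9 | bis-TES C4′ enone with THP-protected C20′ OH | C=C(COC1CCCCO1)C(=O)CC[C@](C)(C[C@@H](/C=C(\C)CCC=C(C)C)O[Si](CC)(CC)CC)O[Si](CC)(CC)CC
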